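I was asked two things about these flasks: a row of end amounts of complex with two exchanged, and the shape of that row.

    starting complex + incoming ligand ⇌ leaving ligand + complex with one exchanged (K1 = 2.3, k1 = 22 M⁻¹ s⁻¹)
    complex with one exchanged + incoming ligand ⇌ leaving ligand + complex with two exchanged (K2 = 27, k2 = 26 M⁻¹ s⁻¹)
    complex with two exchanged + incoming ligand ⇌ leaving ligand + complex with three exchanged (K3 = 1.6, k3 = 34 M⁻¹ s⁻¹)
    complex with three exchanged + incoming ligand ⇌ leaving ligand + complex with four exchanged (K4 = 4.7, k4 = 23 M⁻¹ s⁻¹)
    starting complex + complex with one exchanged → side product (k5 = 0.56 M⁻¹ s⁻¹)
    complex with two exchanged ⇌ isomer of the product (K6 = 0.43, k6 = 0.0067 s⁻¹)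

common to all: starting complex 5.0 mM; leaving ligand 25.0 mM; time 3.0 min
- midnight: incoming ligand 2.00 mM
- dusk: incoming ligand 6.00 mM
- dawn: incoming ligand 15.0 mM
- spring: incoming ligand 50.0 mM

1. amount of complex with two exchanged at the end, in percent of the starting complex charged for midnight, dusk, dawn, spring, in this order
2. how that number moves from the first to the last of them (rises, then falls / falls all the way / hardly changes / rises all the way / falls, then rises)

- percentages count the starting complex that a species holds: one side product counts as two
- "hardly changes" means that all values lie within two and a half points (for a concentration: within two and a half percent of the largest)
- run time (midnight): 3.0 min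

**Time enough.** In the midnight flask, counting forward rates, starting complex exchanged with a half-life of 0.26 min and complex with two exchanged with one of 0.17 min, while the isomer relaxed with a half-life of 0.518 min. Each is shorter than the run of 3.0 min . The dawn and spring flasks hold more incoming ligand, so I took their exchange to be at rest by the end, and I set the side product aside.

**Ligand balance.** Every exchange spends one incoming ligand and frees one leaving ligand. Full exchange needs 20.0 mM of incoming ligand. The dawn charge of 15.0 mM is less than that, so, counted against full exchange, incoming ligand is the limiting reagent in the dawn flask. The spring charge of 50.0 mM is more, so, counted the same way, the complex is the limiting reagent in the spring flask.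

**Midpoint charge.** At rest, each exchange holds the next complex over the one before it at its equilibrium constant times the ligand ratio, incoming over leaving ligand. Starting complex and complex with four exchanged therefore stand equal at a ratio of 0.215. With the two ends of the chain equal, I took complex with two exchanged, its middle member, as the top. Two exchanges per complex spend 10.0 mM of incoming ligand and raise leaving ligand to 35.0 mM. Adding what that ratio requires gives 17.5 mM, the midpoint charge: the incoming ligand charged, with these amounts of complex and leaving ligand, that reaches two exchanges per complex at that ratio.

**Dawn against spring.** These two flasks differ in their charge of incoming ligand. The dawn charge is less than the midpoint charge, so I expected that flask just short of the top, with midnight and dusk lower still. The spring charge is more. Even full exchange there leaves a ratio of 0.667, which is above 0.215, so I expected that flask well past the top. I committed to a row that rises to dawn and falls to spring, and my reckoning gave no row of numbers.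

**The forecast.** It gave 4.9 %, 18 %, 37 % and 13.7 %, a row that rises, then falls, saying that the complex “builds as ligand is added, peaks around 15 mM”.

**The outcome.** The simulation gave 5.00 %, 19.1 %, 36.9 % and 13.6 %, a row that rises, then falls, turning at 17 mM against my midpoint charge of 17.5 mM. The dawn flask ended at a ligand ratio of 0.178, below 0.215, and the spring flask at 0.784, above it. Complex with two exchanged stayed in the spring flask through the way back from complex with three exchanged and leaving ligand. In the run with that way back taken away the shape changes, and the spring flask holds 0 % instead of 13.6 %.

(The numbers of this flask were drawn at random within sensible limits, and the outcome is calculated.)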